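**Retrosynthetic overview**
- The tertiary orsellinate at C6 (cyclohexenone numbering: C1 carbonyl, C2 methyl, C3 side chain, C5 hydroxyl) is cut at the C6–O bond to a C6 enolate and an electrophilic aroyloxy donor (diaroyl peroxide). The C6 methyl is cut to the same enolate and MeI. Both enter anti to the C5 silyloxy group.
- The cyclohexenone is cut at C1–C2 and C3–C4 to a prochiral 3-silyloxycyclobutanone and an internal alkyne: a formal [4+2] ring expansion on zerovalent nickel that also sets C5 by desymmetrisation.
- Enabling feature: the 2-methyl-3-alkylcyclohex-2-enone ring. C2=C3 with its methyl and 2-oxopentyl arms is an internal alkyne in disguise. C1(=O)–C6–C5(O)–C4 is a cyclobutanone whose mirror plane runs through C1 and C5. The side-chain ketone sits β to C3, so it can be carried as an enol silane conjugated to the alkyne (a 2-silyloxy-1,3-enyne) that steers the regiochemistry.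
- Ring order: only the carbocycle is built (step 8); the arene is bought as orsellinic acid. The enyne comes from 1-propynyllithium and 1,2-epoxypentane.

Key step: step 8

Remark: 3-[(tert-butyldimethylsilyl)oxy]cyclobutan-1-one is taken as a catalogue compound (otherwise one silylation from 3-hydroxycyclobutan-1-one), and racemic 1,2-epoxypentane is used because its stereocentre is oxidised away.

**Step 1**
Reactants: 1 1-propynyllithium; 2 1,2-epoxypentane (racemic)
Product: 3 oct-6-yn-4-ol (racemic)
Conditions: THF/DMPU, −78 °C → rt; aq. NH4Cl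
Reagents that add atoms: none
Why: SN2 opening of the terminal epoxide at its CH2 carbon by the lithium acetylide should give the homopropargylic alcohol, whose carbinol centre is removed in step 2.

**Step 2**
Reactants: 3 oct-6-yn-4-ol
Product: 4 oct-6-yn-4-one
Conditions: Dess–Martin periodinane, NaHCO3, CH2Cl2, 0 °C → rt; used at once
Reagents that add atoms: none
Why: Dess–Martin oxidation under buffered, base-free conditions should give the β,γ-alkynyl ketone without prototropic shift to the allenyl ketone.

**Step 3**
Reactants: 4 oct-6-yn-4-one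
Product: 5 (Z)-tert-butyldimethyl[(oct-4-en-6-yn-4-yl)oxy]silane
Conditions: t-BuMe2SiOTf, Et3N, CH2Cl2, −78 → 0 °C
Reagents that add atoms: tert-butyldimethylsilyl trifluoromethanesulfonate, CC(C)(C)[Si](C)(C)OS(=O)(=O)C(F)(F)F
Why: Soft enolisation removes the doubly activated propargylic α-proton and O-silylation should give the conjugated 2-silyloxy-1,3-enyne, the Z isomer being expected and the geometry being without consequence.

**Step 4**
Reactants: 6 orsellinic acid (2,4-dihydroxy-6-methylbenzoic acid)
Product: 8 2,4-bis[(tert-butyldimethylsilyl)oxy]-6-methylbenzoic acid, via tris-silylated orsellinate 7 (not isolated)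
Conditions: t-BuMe2SiCl, imidazole, DMF, rt; then AcOH/THF/H2O, rt
Reagents that add atoms: tert-butyldimethylsilyl chloride, CC(C)(C)[Si](C)(C)Cl
Why: Exhaustive silylation followed by selective hydrolysis of the far more labile silyl ester should leave both phenolic silyl ethers and the free acid.

**Step 5**
Reactants: 8 2,4-bis[(tert-butyldimethylsilyl)oxy]-6-methylbenzoic acid
Product: 9 2,4-bis[(tert-butyldimethylsilyl)oxy]-6-methylbenzoyl chloride
Conditions: 1-chloro-N,N,2-trimethylprop-1-en-1-amine, CH2Cl2, 0 °C → rt; volatiles removed, used crude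
Reagents that add atoms: 1-chloro-N,N,2-trimethylprop-1-en-1-amine, CC(C)=C(Cl)N(C)C
Why: Acid chloride formation with the α-chloroenamine proceeds under neutral conditions, so the hindered acid should be activated without loss of the aryl silyl ethers.

**Step 6**
Reactants: 9 2,4-bis[(tert-butyldimethylsilyl)oxy]-6-methylbenzoyl chloride
Product: 10 2,4-bis[(tert-butyldimethylsilyl)oxy]-6-methylperoxybenzoic acid
Conditions: H2O2 (excess, dried ethereal solution), pyridine, Et2O, −20 → 0 °C, slow addition of 9; cold aqueous wash, used at once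
Reagents that add atoms: hydrogen peroxide, OO
Why: Perhydrolysis of the acid chloride (nucleophilic acyl substitution by hydrogen peroxide, pyridine as acid scavenger and acyl-transfer catalyst) with the peroxide in excess and inverse addition should stop at the peroxy acid, and the non-aqueous, weakly basic medium should spare the aryl silyl ethers.

**Step 7**
Reactants: 10 2,4-bis[(tert-butyldimethylsilyl)oxy]-6-methylperoxybenzoic acid; 9 2,4-bis[(tert-butyldimethylsilyl)oxy]-6-methylbenzoyl chloride
Product: 11 bis{2,4-bis[(tert-butyldimethylsilyl)oxy]-6-methylbenzoyl} peroxide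
Conditions: pyridine, CH2Cl2, −20 → 0 °C; kept cold in solution
Reagents that add atoms: none
Why: O-Acylation of a peroxy acid by an acyl chloride is the classical synthesis of diacyl peroxides and should give the electrophilic aroyloxy donor from one molecule each of 10 and 9.

**Step 8**
Reactants: 5 (Z)-tert-butyldimethyl[(oct-4-en-6-yn-4-yl)oxy]silane; 12 3-[(tert-butyldimethylsilyl)oxy]cyclobutan-1-one
Product: 13 (5S)-5-[(tert-butyldimethylsilyl)oxy]-3-[(1Z)-2-[(tert-butyldimethylsilyl)oxy]pent-1-en-1-yl]-2-methylcyclohex-2-en-1-one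
Conditions: Ni(cod)2 (10 mol %), BINOL-derived N,N-bis(1-phenylethyl)phosphoramidite (single enantiomer, 20 mol %), toluene, 80–100 °C, slow addition of 5
Reagents that add atoms: none
Why: Proposed new method: zerovalent nickel should join the ketone carbonyl carbon to the methyl-bearing alkyne carbon by oxidative cyclisation (nickel on the alkenyl-bearing carbon), open the strained spiro-cyclobutane by β-carbon elimination to a seven-membered alkyl(alkenyl) divalent nickel ring, and close the cyclohexenone by C(sp2)–C(sp3) reductive elimination, so that the alkyne is inserted into one acyl–CH2 bond. The closest known reaction types are the nickel-catalysed intermolecular insertion of internal alkynes into cyclobutanones with achiral phosphines, the regioselective insertion of 1,3-enynes into four-membered heterocyclic ketones, and the enantioselective intramolecular alkene insertion into 3-substituted cyclobutanones with nickel–phosphoramidite catalysts; the enantioselective intermolecular alkyne version on a 3-silyloxycyclobutanone is not known. The six-membered ring is closed by ring expansion (four ring carbons of the ketone plus two alkyne carbons), the last bond coming from reductive elimination out of the metallacycle and not from a Baldwin-type cyclisation. The only new stereocentre, C5, has no bond made or broken: it becomes stereogenic when the chiral ligand on nickel selects one of the two enantiotopic C(O)–CH2 bonds in the β-carbon elimination, and the ligand antipode that gives the 5S product must be found by trial. The step needs the alkyne orientation with methyl next to the carbonyl, which the conjugated enol silane alkene (holding nickel on its own alkyne carbon) and the small methyl group should secure; it also needs reductive elimination to outrun β-hydride and β-silyloxy elimination, for which the poor leaving ability of the bulky silyloxy group is relied on, with slow enyne addition against oligomerisation.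

**Step 9**
Reactants: 13 (5S)-5-[(tert-butyldimethylsilyl)oxy]-3-[(1Z)-2-[(tert-butyldimethylsilyl)oxy]pent-1-en-1-yl]-2-methylcyclohex-2-en-1-one
Product: 15 (5S,6R)-5-[(tert-butyldimethylsilyl)oxy]-3-[(1Z)-2-[(tert-butyldimethylsilyl)oxy]pent-1-en-1-yl]-2,6-dimethylcyclohex-2-en-1-one, via lithium dienolate 14 (not isolated)
Conditions: LiN(iPr)2, THF, −78 °C; MeI, −78 → −40 °C
Reagents that add atoms: iodomethane, CI
Why: Kinetic α'-deprotonation of the enone and enolate alkylation should place the methyl at C6 anti to the C5 silyloxy group; this C6 configuration is erased again in step 10.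

**Step 10**
Reactants: 15 (5S,6R)-5-[(tert-butyldimethylsilyl)oxy]-3-[(1Z)-2-[(tert-butyldimethylsilyl)oxy]pent-1-en-1-yl]-2,6-dimethylcyclohex-2-en-1-one; 11 bis{2,4-bis[(tert-butyldimethylsilyl)oxy]-6-methylbenzoyl} peroxide
Product: 17 (1R,6S)-6-[(tert-butyldimethylsilyl)oxy]-4-[(1Z)-2-[(tert-butyldimethylsilyl)oxy]pent-1-en-1-yl]-1,3-dimethyl-2-oxocyclohex-3-en-1-yl 2,4-bis[(tert-butyldimethylsilyl)oxy]-6-methylbenzoate, via lithium dienolate 16 (not isolated)
Conditions: LiN(iPr)2, THF, −78 → −40 °C; then 11, −78 → −20 °C; aq. NH4Cl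
Reagents that add atoms: none
Why: Electrophilic α-acyloxylation of the tetrasubstituted enolate by the diaroyl peroxide (enolate carbon attacks the O–O bond) should form the hindered tertiary ester C–O bond directly, and A(1,2) strain with the C6 methyl should hold the C5 silyloxy group pseudoaxial so that the reagent enters anti to it, setting the quaternary centre with its oxygen trans to the C5 oxygen.

**Step 11**
Reactants: 17 (1R,6S)-6-[(tert-butyldimethylsilyl)oxy]-4-[(1Z)-2-[(tert-butyldimethylsilyl)oxy]pent-1-en-1-yl]-1,3-dimethyl-2-oxocyclohex-3-en-1-yl 2,4-bis[(tert-butyldimethylsilyl)oxy]-6-methylbenzoate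
Product: 18 talarophilone, (1R,6S)-6-hydroxy-1,3-dimethyl-2-oxo-4-(2-oxopentyl)cyclohex-3-en-1-yl 2,4-dihydroxy-6-methylbenzoate
Conditions: HF·pyridine, pyridine, THF, 0 °C → rt
Reagents that add atoms: none
Why: Fluoride-mediated desilylation should free both phenols and the secondary alcohol and protonate the enol silane at carbon to release the 2-oxopentyl ketone, under buffered conditions that avoid retro-aldol cleavage, acyl migration and β-elimination.

**Compound list**
1 | 1-propynyllithium | [Li]C#CC | starting material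
2 | 1,2-epoxypentane (racemic) | CCCC1CO1 | starting material
3 | oct-6-yn-4-ol (racemic) | CCCC(O)CC#CC | intermediate
4 | oct-6-yn-4-one | CCCC(=O)CC#CC | intermediate
5 | (Z)-tert-butyldimethyl[(oct-4-en-6-yn-4-yl)oxy]silane | CCC/C(O[Si](C)(C)C(C)(C)C)=C/C#CC | intermediate
6 | orsellinic acid (2,4-dihydroxy-6-methylbenzoic acid) | Cc1cc(O)cc(O)c1C(=O)O | starting material
7 | tert-butyldimethylsilyl 2,4-bis[(tert-butyldimethylsilyl)oxy]-6-methylbenzoate | Cc1cc(O[Si](C)(C)C(C)(C)C)cc(O[Si](C)(C)C(C)(C)C)c1C(=O)O[Si](C)(C)C(C)(C)C | intermediate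
8 | 2,4-bis[(tert-butyldimethylsilyl)oxy]-6-methylbenzoic acid | Cc1cc(O[Si](C)(C)C(C)(C)C)cc(O[Si](C)(C)C(C)(C)C)c1C(=O)O | intermediate
9 | 2,4-bis[(tert-butyldimethylsilyl)oxy]-6-methylbenzoyl chloride | Cc1cc(O[Si](C)(C)C(C)(C)C)cc(O[Si](C)(C)C(C)(C)C)c1C(=O)Cl | intermediate
10 | 2,4-bis[(tert-butyldimethylsilyl)oxy]-6-methylperoxybenzoic acid | Cc1cc(O[Si](C)(C)C(C)(C)C)cc(O[Si](C)(C)C(C)(C)C)c1C(=O)OO | intermediate
11 | bis{2,4-bis[(tert-butyldimethylsilyl)oxy]-6-methylbenzoyl} peroxide | Cc1cc(O[Si](C)(C)C(C)(C)C)cc(O[Si](C)(C)C(C)(C)C)c1C(=O)OOC(=O)c1c(C)cc(O[Si](C)(C)C(C)(C)C)cc1O[Si](C)(C)C(C)(C)C | intermediate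
12 | 3-[(tert-butyldimethylsilyl)oxy]cyclobutan-1-one | O=C1CC(O[Si](C)(C)C(C)(C)C)C1 | starting material
13 | (5S)-5-[(tert-butyldimethylsilyl)oxy]-3-[(1Z)-2-[(tert-butyldimethylsilyl)oxy]pent-1-en-1-yl]-2-methylcyclohex-2-en-1-one | CCC/C(O[Si](C)(C)C(C)(C)C)=C/C1=C(C)C(=O)C[C@@H](O[Si](C)(C)C(C)(C)C)C1 | intermediate
14 | lithium dienolate of 13 (O–Li on C1, C1=C6) | CCC/C(O[Si](C)(C)C(C)(C)C)=C/C1=C(C)C(O[Li])=C[C@@H](O[Si](C)(C)C(C)(C)C)C1 | intermediate
15 | (5S,6R)-5-[(tert-butyldimethylsilyl)oxy]-3-[(1Z)-2-[(tert-butyldimethylsilyl)oxy]pent-1-en-1-yl]-2,6-dimethylcyclohex-2-en-1-one | CCC/C(O[Si](C)(C)C(C)(C)C)=C/C1=C(C)C(=O)[C@H](C)[C@@H](O[Si](C)(C)C(C)(C)C)C1 | intermediate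
16 | lithium dienolate of 15 (O–Li on C1, C1=C6) | CCC/C(O[Si](C)(C)C(C)(C)C)=C/C1=C(C)C(O[Li])=C(C)[C@@H](O[Si](C)(C)C(C)(C)C)C1 | intermediate
17 | (1R,6S)-6-[(tert-butyldimethylsilyl)oxy]-4-[(1Z)-2-[(tert-butyldimethylsilyl)oxy]pent-1-en-1-yl]-1,3-dimethyl-2-oxocyclohex-3-en-1-yl 2,4-bis[(tert-butyldimethylsilyl)oxy]-6-methylbenzoate | CCC/C(O[Si](C)(C)C(C)(C)C)=C/C1=C(C)C(=O)[C@](C)(OC(=O)c2c(C)cc(O[Si](C)(C)C(C)(C)C)cc2O[Si](C)(C)C(C)(C)C)[C@@H](O[Si](C)(C)C(C)(C)C)C1 | intermediate
18 | talarophilone, (1R,6S)-6-hydroxy-1,3-dimethyl-2-oxo-4-(2-oxopentyl)cyclohex-3-en-1-yl 2,4-dihydroxy-6-methylbenzoate | CCCC(=O)CC1=C(C)C(=O)[C@](C)(OC(=O)c2c(C)cc(O)cc2O)[C@@H](O)C1 | target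

**Count**
Total steps: 11. Longest linear sequence: 7 (steps 1, 2, 3, 8, 9, 10, 11).

**Steps most likely to fail**

Step 8. The chiral nickel catalyst may not distinguish the two enantiotopic acyl–CH2 bonds well enough, or the metallacycle may be lost by β-silyloxy or β-hydride elimination. The fallback sets the configuration before the annulation by known chemistry and sets out from 12. Enantioselective deprotonation with a chiral lithium amide (lithium bis(1-phenylethyl)amide, the antipode that gives the S product, Me3SiCl present, THF, −100 °C) should give (S)-3-[(tert-butyldimethylsilyl)oxy]-1-[(trimethylsilyl)oxy]cyclobut-1-ene F1. MeLi (THF, 0 °C) then releases lithium (S)-3-[(tert-butyldimethylsilyl)oxy]cyclobut-1-en-1-olate F2, which is methylated with MeI at −78 °C anti to the silyloxy group to give (2R,3S)-3-[(tert-butyldimethylsilyl)oxy]-2-methylcyclobutan-1-one F3. F3 and 5 are then joined with the achiral catalyst Ni(cod)2/PCy3 (toluene, 100 °C); the alkyne should insert into the less substituted acyl–CH2 bond, as it does with 2-substituted four-membered heterocyclic ketones. The route is rejoined at 15, so the enolate methylation of step 9, with its own hazard of silyloxy loss and aromatisation, is bypassed as well.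

Step 10. The enolate may attack a peroxide carbonyl (acyl transfer) instead of the O–O bond, deprotonation of the tertiary C6–H may be slow enough for E1cB loss of the silyloxy group and aromatisation, or facial control with the bulky peroxide may be poor. The fallback makes the C–O bond in two stages and sets out from 15 and 9, so that peroxy acid 10 and peroxide 11 are not needed. Dienolate 16, generated as in step 10, is hydroxylated with 3-phenyl-2-(phenylsulfonyl)oxaziridine (THF, −78 °C) to (5S,6R)-5-[(tert-butyldimethylsilyl)oxy]-3-[(1Z)-2-[(tert-butyldimethylsilyl)oxy]pent-1-en-1-yl]-6-hydroxy-2,6-dimethylcyclohex-2-en-1-one F4. F4 is deprotonated with LiN(SiMe3)2 (THF, −78 °C) to lithium (1R,6S)-6-[(tert-butyldimethylsilyl)oxy]-4-[(1Z)-2-[(tert-butyldimethylsilyl)oxy]pent-1-en-1-yl]-1,3-dimethyl-2-oxocyclohex-3-en-1-olate F5, which is acylated with acid chloride 9 on warming to rt. The route is rejoined at 17.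

Step 3. The β,γ-alkynyl ketone may isomerise to the allenyl ketone and the conjugated dienone faster than it is O-silylated. The fallback assembles the enyne without making 4 and sets out from 1. 1-Bromopentan-2-one F6 (purchased) is enol-silylated toward the brominated carbon (t-BuMe2SiOTf, Et3N, CH2Cl2) to (Z)-[(1-bromopent-1-en-2-yl)oxy](tert-butyl)dimethylsilane F7. Compound 1 is transmetalated with ZnCl2 (THF, 0 °C) to prop-1-yn-1-ylzinc chloride F8, and Negishi coupling of F7 with F8 (Pd(PPh3)4 cat., THF, rt) should give the enyne with retention of alkene geometry. The route is rejoined at 5.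

**Further compounds**
F1 | step 8 | (S)-3-[(tert-butyldimethylsilyl)oxy]-1-[(trimethylsilyl)oxy]cyclobut-1-ene | C[Si](C)(C)OC1=C[C@@H](O[Si](C)(C)C(C)(C)C)C1
F2 | step 8 | lithium (S)-3-[(tert-butyldimethylsilyl)oxy]cyclobut-1-en-1-olate | [Li]OC1=C[C@@H](O[Si](C)(C)C(C)(C)C)C1
F3 | step 8 | (2R,3S)-3-[(tert-butyldimethylsilyl)oxy]-2-methylcyclobutan-1-one | O=C1[C@H](C)[C@@H](O[Si](C)(C)C(C)(C)C)C1
F4 | step 10 | (5S,6R)-5-[(tert-butyldimethylsilyl)oxy]-3-[(1Z)-2-[(tert-butyldimethylsilyl)oxy]pent-1-en-1-yl]-6-hydroxy-2,6-dimethylcyclohex-2-en-1-one | CCC/C(O[Si](C)(C)C(C)(C)C)=C/C1=C(C)C(=O)[C@](C)(O)[C@@H](O[Si](C)(C)C(C)(C)C)C1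
F5 | step 10 | lithium (1R,6S)-6-[(tert-butyldimethylsilyl)oxy]-4-[(1Z)-2-[(tert-butyldimethylsilyl)oxy]pent-1-en-1-yl]-1,3-dimethyl-2-oxocyclohex-3-en-1-olate | CCC/C(O[Si](C)(C)C(C)(C)C)=C/C1=C(C)C(=O)[C@](C)(O[Li])[C@@H](O[Si](C)(C)C(C)(C)C)C1
F6 | step 3 | 1-bromopentan-2-one | CCCC(=O)CBr
F7 | step 3 | (Z)-[(1-bromopent-1-en-2-yl)oxy](tert-butyl)dimethylsilane | CCC/C(O[Si](C)(C)C(C)(C)C)=C/Br
F8 | step 3 | prop-1-yn-1-ylzinc chloride | CC#C[Zn]Cl
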